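## Structural features

The target is a flavonol: a 4H-chromen-4-one in which benzo ring A is fused at C4a–C8a to γ-pyranone ring C, with a 4-methoxyphenyl ring B on C2 and hydroxyl groups on C3, C5 and C7. Ring A is a phloroglucinol nucleus (oxygen on C5, C7 and C8a) whose only hydrogen is at C6. C4a carries the C4 carbonyl, and C8 carries a 2-methylbut-3-en-2-yl (1,1-dimethylallyl) group through a quaternary carbon. There is no stereocenter and no alkene geometry to control. The fragile points are the terminal vinyl group (it rules out hydrogenolysis, and under strong acid O7 can add to it to give a dihydrofuran), the oxidation-prone 3-hydroxypyranone and polyphenol, and the 4'-methyl ether, which must survive when the other oxygen substituents are unmasked. The real difficulty is the aryl–C(quaternary) bond at C8, the most crowded ring position, flanked by O7 and O1, and its placement at C8 and not at C6, which amounts to telling O5 from O7 and O1 in a phloroglucinol. The key step exploits the fact that C8 lies between two oxygen-bearing carbons (C7 and C8a), with the third oxygen-bearing carbon (C5) para to it. This is the pattern that a benzannulation of an ynol silyl ether (bringing C8 with its tert-alkyl group and one neighbouring C–O) with a 3-alkoxycyclobutenone (bringing the other four ring carbons, its alkoxy carbon ending para) writes directly, the three oxygens arriving differentiated as OH, OSi and OEt.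

## Logic of the disconnections

**18 ⇒ 17.** The O5–ethyl and O7–CH2OCH3 bonds are cut. The ethyl group on O5 is the tag that has kept O5 distinct from O1 and O7 since ring A was made, and the acetal on O7 keeps the chalcone stage electrophilic. Nothing is gained in skeleton, but both groups can fall in one operation. The forward step needs a reagent that dealkylates O5 through chelation with the C4 carbonyl and leaves the unchelated 4'-methyl ether and the vinyl group alone.

**17 ⇒ 15.** The O1–C2 bond and the C3–O bond are cut, which opens ring C to a 2'-hydroxychalcone. One oxidative cyclization builds the pyranone and the 3-hydroxyl together. The forward step must close through the phenolic oxygen next to the tert-alkyl carbon, which is the only free oxygen ortho to the carbonyl because the other is ethylated. It must close at the β-carbon (six-membered ring) and not the α-carbon, with an oxidant that spares the vinyl group.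

**15 ⇒ 13 + 14.** The enone Cα=Cβ bond is cut. Ring B leaves as commercial 14 and a methyl ketone remains. The forward step is an aldol condensation on a hindered, hydrogen-bonded aryl methyl ketone.

**13 ⇒ 12.** The O–CH2OCH3 bond on the hydroxyl para to the acetyl group is cut. The forward step must select that hydroxyl over the chelated one between acetyl and tert-alkyl.

**12 ⇒ 11.** The aryl–acetyl bond (C4a–C4 of the target) is cut. 11 has a mirror plane through its C2 and C5, so its two ring CH positions are equivalent and acylation has no regiochemical choice. The forward step must C-acylate once, under conditions the vinyl group tolerates.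

**11 ⇒ 4 + 5 (key disconnection).** Ring A is dismantled. The two ring bonds that join the alkyne-derived carbon pair to the four-carbon unit are cut (C1–C2 and C3–C4 in the numbering of phenol 10), together with the O–Si bond. The aryl–C(quaternary) bond is thereby taken out of the problem, because it already exists in 4 as an sp–sp3 bond. The position of the tert-alkyl group between two oxygens, and the capping of the para oxygen alone, follow from the mechanism. A fully substituted, oxygen-differentiated ring thus comes from a C7 ynol ether and a commercial C4 cyclobutenone. In one sentence, the route is: ring A is created by thermal benzannulation of 4 with 5. The forward step demands a ketene–alkyne [2+2] at an alkyne carbon bearing a quaternary substituent, and a thermal window that 4 survives.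

**4 ⇒ 1.** The C≡C unit is cut between the oxygen-bearing carbon (the ester carbonyl carbon of 1) and the carbon bearing the tert-alkyl group (supplied by CH2Br2). This leads back to a commercial ester. The forward step demands addition of a carbenoid to a hindered but non-enolizable ester and a 1,2-shift of a tertiary alkyl group.

## Other disconnections considered

**Alternative 1:** Cut the C8–C(quaternary) bond as a [3,3] shift. The forward key step is an aromatic Claisen rearrangement (thermal or promoted by Eu(fod)3) of the 7-O-prenyl ether A1, 3,5-dihydroxy-2-(4-methoxyphenyl)-7-[(3-methylbut-2-en-1-yl)oxy]-4H-chromen-4-one. It moves the prenyl group from O7 to an ortho carbon with allylic inversion and so creates the 1,1-dimethylallyl group. This is the plan that comes to mind first.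
- O7 has two ortho carbons, C6 and C8, and the shift can reach either. A preference for C8 rests only on a modest bond-order bias of the chromone.
- The heat needed invites the further rearrangement and cycloetherification typical of ortho-(1,1-dimethylallyl)phenols.
- A1 itself needs selective 7-O-prenylation of a triol.
- The chosen plan has no C6/C8 choice at any stage.

**Alternative 2:** Cut the same C8–C bond as a cross-coupling. The forward key step is a γ-selective (branched) allyl–aryl Suzuki–Miyaura coupling of the 8-iodide A2, 8-iodo-3,5,7-tris(methoxymethoxy)-2-(4-methoxyphenyl)-4H-chromen-4-one, with 3-methylbut-2-en-1-ylboronic acid pinacol ester under zerovalent palladium catalysis (Pd2(dba)3 with a bulky biarylphosphine).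
- Reductive elimination would have to form a quaternary carbon on an aryl carbon carrying two ortho oxygen substituents. That is the situation in which the linear (α) product and protodehalogenation are expected to compete.
- Making A2 requires a C8-selective iodination, which is the C6/C8 problem again.
- The sequence (flavonol, protection, iodination, coupling, deprotection) is longer than the chosen one.

**Alternative 3:** Cut the C2–C1' bond between rings C and B. The forward key step is a twofold C–H coupling of the 2-unsubstituted chromonol A3, 5-ethoxy-3-hydroxy-7-(methoxymethoxy)-8-(2-methylbut-3-en-2-yl)-4H-chromen-4-one, with anisole under divalent palladium catalysis (Pd(OAc)2, AgOAc as oxidant).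
- Palladation at C2 of a chromone is plausible, but anisole offers ortho and para positions, and the free enolic 3-hydroxyl is exposed to the oxidant.
- The disconnection leaves the ring A problem untouched, since A3 still needs the C8 tert-alkyl group. It can only be added to another strategy, not replace it.
- The chalcone route brings in ring B at no cost from 14.

Key step: step 2

Assumption: methyl 2,2-dimethylbut-3-enoate 1 and 3-ethoxycyclobut-2-en-1-one 5 are taken as catalogue compounds (1 is otherwise one esterification from the commercial acid).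

## Route

Step 1
Reactants: 1 methyl 2,2-dimethylbut-3-enoate
Product: 4 [(3,3-dimethylpent-4-en-1-yn-1-yl)oxy]tri(propan-2-yl)silane, via dibromo enolate 2 (not isolated), via lithium ynolate 3 (not isolated)
Conditions: CH2Br2, lithium 2,2,6,6-tetramethylpiperidide (LiTMP, 2.1 equiv), THF, –78 °C; n-BuLi, –78 → 0 °C; i-Pr3SiCl, –78 °C → rt
Reagents that add atoms: dibromomethane, BrCBr; chlorotri(propan-2-yl)silane, CC(C)[Si](Cl)(C(C)C)C(C)C
Why: Kowalski ester homologation stopped at the ynolate: LiCHBr2 adds to the non-enolizable ester and collapse plus deprotonation give 2, then bromine–lithium exchange gives a carbenoid whose tert-alkyl group migrates (1,2-shift) to form ynolate 3. The bulky silyl chloride then silylates 3 on oxygen and not on carbon.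

Step 2
Reactants: 4 [(3,3-dimethylpent-4-en-1-yn-1-yl)oxy]tri(propan-2-yl)silane; 5 3-ethoxycyclobut-2-en-1-one
Product: 11 5-ethoxy-2-(2-methylbut-3-en-2-yl)benzene-1,3-diol, via vinylketene 6 (not isolated), via vinylcyclobutenone 7 (not isolated), via dienylketene 8 (not isolated), via cyclohexadienone 9 (not isolated), via monosilyl ether 10 (not isolated)
Conditions: 5 (1.5 equiv), toluene, 80 → 110 °C, sealed vessel; then n-Bu4NF, THF, 0 °C → rt; aq NH4Cl work-up
Reagents that add atoms: none
Why: Danheiser benzannulation in its siloxyalkyne form, a cascade of four thermal pericyclic events. 4π electrocyclic opening of 5 gives vinylketene 6, whose ketene C=C adds to 4 in a [2+2] with regiochemistry fixed by the polarization of the ynol ether: the alkyne carbon remote from oxygen, the one bearing the tert-alkyl group, bonds to the ketene carbonyl carbon, giving 7. 4π opening of 7 (reversible, funnelled through the geometry with the ethoxyvinyl group cis to the ketene) gives dienylketene 8, and a 6π disrotatory electrocyclization closes ring A as dienone 9, which tautomerizes to phenol 10. The four-membered ring of 7 is thus closed by ketene–alkyne [2+2], and the six-membered ring by 6π electrocyclization between the ketene carbon and the terminal CH2 of 8. No stereocenter survives, since 7 is a racemic transient that is flattened on aromatization. The selectivity needed is constitutional (tert-alkyl between OH and OSi, ethoxy para to it) and follows from the mechanism: the two alkyne carbons are inserted between C1 and C2 of 5, so C3 of 5, the ethoxy carbon, ends para to the tert-alkyl carbon. A 3-oxygenated cyclobutenone is a competent partner in principle because the cascade's own second ring opening (7 to 8) is that of a 3-siloxycyclobutenone. Fluoride then removes the silyl group and gives mirror-symmetric 11, in which only the oxygen para to the tert-alkyl group is capped.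

Step 3
Reactants: 11 5-ethoxy-2-(2-methylbut-3-en-2-yl)benzene-1,3-diol
Product: 12 1-[6-ethoxy-2,4-dihydroxy-3-(2-methylbut-3-en-2-yl)phenyl]ethan-1-one
Conditions: Ac2O (1.05 equiv), BF3·OEt2, CH2Cl2, –20 → 0 °C; aq NaOAc work-up
Reagents that add atoms: acetic anhydride, CC(=O)OC(C)=O
Why: Friedel–Crafts C-acetylation of a phloroglucinol-type nucleus, where the two free ring positions are equivalent by the mirror symmetry of 11 so that only one ketone can form. The chelated ketone deactivates the ring against a second acylation. The low temperature and the poor basicity of a monosubstituted vinyl group on a quaternary carbon should protect the olefin.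

Step 4
Reactants: 12 1-[6-ethoxy-2,4-dihydroxy-3-(2-methylbut-3-en-2-yl)phenyl]ethan-1-one
Product: 13 1-[6-ethoxy-2-hydroxy-4-(methoxymethoxy)-3-(2-methylbut-3-en-2-yl)phenyl]ethan-1-one
Conditions: MOMCl (1.1 equiv), i-Pr2NEt, CH2Cl2, 0 °C → rt
Reagents that add atoms: chloromethyl methyl ether, COCCl
Why: O-alkylation (acetal protection) of the more acidic hydroxyl para to the ketone, which is not hydrogen-bonded. The other hydroxyl is locked in a hydrogen bond to the carbonyl and walled in by the acetyl and tert-alkyl groups.

Step 5
Reactants: 13 1-[6-ethoxy-2-hydroxy-4-(methoxymethoxy)-3-(2-methylbut-3-en-2-yl)phenyl]ethan-1-one; 14 4-methoxybenzaldehyde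
Product: 15 (2E)-1-[6-ethoxy-2-hydroxy-4-(methoxymethoxy)-3-(2-methylbut-3-en-2-yl)phenyl]-3-(4-methoxyphenyl)prop-2-en-1-one
Conditions: KOH, EtOH–H2O, 0 °C → rt
Reagents that add atoms: none
Why: Claisen–Schmidt condensation with a non-enolizable aldehyde, where E1cB dehydration of the aldol gives the conjugated E-enone. The ethers, the acetal and the vinyl group are inert to aqueous alkali.

Step 6
Reactants: 15 (2E)-1-[6-ethoxy-2-hydroxy-4-(methoxymethoxy)-3-(2-methylbut-3-en-2-yl)phenyl]-3-(4-methoxyphenyl)prop-2-en-1-one
Product: 17 5-ethoxy-3-hydroxy-7-(methoxymethoxy)-2-(4-methoxyphenyl)-8-(2-methylbut-3-en-2-yl)-4H-chromen-4-one, via trans-dihydroflavonol 16 (not isolated)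
Conditions: 30% aq H2O2, NaOH, MeOH, 0 °C → rt
Reagents that add atoms: hydrogen peroxide, OO
Why: Algar–Flynn–Oyamada oxidation: hydroperoxide oxygenates the enone while the 2'-phenoxide closes on the β-carbon (six-membered closure, helped by the 4-methoxyphenyl group, which stabilizes positive character there) to give racemic 16, and a second equivalent of oxidant dehydrogenates 16 so that both transient stereocenters vanish. The only free oxygen ortho to the carbonyl is the one next to the tert-alkyl carbon, so the tert-alkyl group must end at C8. Alkaline peroxide does not epoxidize the isolated vinyl group.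

Step 7
Reactants: 17 5-ethoxy-3-hydroxy-7-(methoxymethoxy)-2-(4-methoxyphenyl)-8-(2-methylbut-3-en-2-yl)-4H-chromen-4-one
Product: 18 3,5,7-trihydroxy-2-(4-methoxyphenyl)-8-(2-methylbut-3-en-2-yl)-4H-chromen-4-one
Conditions: BCl3 (excess), CH2Cl2, –78 → 0 °C; MeOH quench
Reagents that add atoms: none
Why: Lewis-acid ether cleavage: BCl3 opens the acetal on O7 and, through the chelate between the C4 carbonyl and O5, delivers chloride to the peri ethyl group. The unchelated 4'-methyl ether should stay at or below 0 °C. The monosubstituted vinyl group on a quaternary carbon is a poor cation precursor and should not be engaged.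

## Compound list

1 | methyl 2,2-dimethylbut-3-enoate | COC(=O)C(C)(C)C=C | starting material
2 | lithium 1,1-dibromo-3,3-dimethylpenta-1,4-dien-2-olate | [Li+].[O-]C(=C(Br)Br)C(C)(C)C=C | intermediate (not isolated)
3 | lithium 3,3-dimethylpent-4-en-1-yn-1-olate | [Li+].[O-]C#CC(C)(C)C=C | intermediate (not isolated)
4 | [(3,3-dimethylpent-4-en-1-yn-1-yl)oxy]tri(propan-2-yl)silane | C=CC(C)(C)C#CO[Si](C(C)C)(C(C)C)C(C)C | intermediate
5 | 3-ethoxycyclobut-2-en-1-one | CCOC1=CC(=O)C1 | starting material
6 | 3-ethoxybuta-1,3-dien-1-one | C=C(OCC)C=C=O | intermediate (not isolated)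
7 | rac-4-(1-ethoxyethenyl)-2-(2-methylbut-3-en-2-yl)-3-{[tri(propan-2-yl)silyl]oxy}cyclobut-2-en-1-one (racemic) | C=CC(C)(C)C1=C(O[Si](C(C)C)(C(C)C)C(C)C)C(C(=C)OCC)C1=O | intermediate (not isolated)
8 | (3E)-5-ethoxy-2-(2-methylbut-3-en-2-yl)-3-{[tri(propan-2-yl)silyl]oxy}hexa-1,3,5-trien-1-one | O=C=C(C(C)(C)C=C)/C(O[Si](C(C)C)(C(C)C)C(C)C)=C\C(OCC)=C | intermediate (not isolated)
9 | 5-ethoxy-2-(2-methylbut-3-en-2-yl)-3-{[tri(propan-2-yl)silyl]oxy}cyclohexa-2,4-dien-1-one | C=CC(C)(C)C1=C(O[Si](C(C)C)(C(C)C)C(C)C)C=C(OCC)CC1=O | intermediate (not isolated)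
10 | 5-ethoxy-2-(2-methylbut-3-en-2-yl)-3-{[tri(propan-2-yl)silyl]oxy}phenol | CCOc1cc(O)c(C(C)(C)C=C)c(O[Si](C(C)C)(C(C)C)C(C)C)c1 | intermediate (not isolated)
11 | 5-ethoxy-2-(2-methylbut-3-en-2-yl)benzene-1,3-diol | CCOc1cc(O)c(C(C)(C)C=C)c(O)c1 | intermediate
12 | 1-[6-ethoxy-2,4-dihydroxy-3-(2-methylbut-3-en-2-yl)phenyl]ethan-1-one | CC(=O)c1c(OCC)cc(O)c(C(C)(C)C=C)c1O | intermediate
13 | 1-[6-ethoxy-2-hydroxy-4-(methoxymethoxy)-3-(2-methylbut-3-en-2-yl)phenyl]ethan-1-one | CC(=O)c1c(OCC)cc(OCOC)c(C(C)(C)C=C)c1O | intermediate
14 | 4-methoxybenzaldehyde | COc1ccc(C=O)cc1 | starting material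
15 | (2E)-1-[6-ethoxy-2-hydroxy-4-(methoxymethoxy)-3-(2-methylbut-3-en-2-yl)phenyl]-3-(4-methoxyphenyl)prop-2-en-1-one | COc1ccc(/C=C/C(=O)c2c(OCC)cc(OCOC)c(C(C)(C)C=C)c2O)cc1 | intermediate
16 | rac-(2R,3R)-5-ethoxy-3-hydroxy-7-(methoxymethoxy)-2-(4-methoxyphenyl)-8-(2-methylbut-3-en-2-yl)-2,3-dihydro-4H-chromen-4-one (trans, racemic; one enantiomer drawn) | COc1ccc([C@@H]2[C@H](C(=O)c3c(OCC)cc(OCOC)c(C(C)(C)C=C)c3O2)O)cc1 | intermediate (not isolated)
17 | 5-ethoxy-3-hydroxy-7-(methoxymethoxy)-2-(4-methoxyphenyl)-8-(2-methylbut-3-en-2-yl)-4H-chromen-4-one | C=CC(C)(C)c1c(OCOC)cc(OCC)c2c(=O)c(O)c(-c3ccc(OC)cc3)oc12 | intermediate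
18 | 3,5,7-trihydroxy-2-(4-methoxyphenyl)-8-(2-methylbut-3-en-2-yl)-4H-chromen-4-one | C=CC(C)(C)c1c(O)cc(O)c2c(=O)c(O)c(-c3ccc(OC)cc3)oc12 | target

## Step count and risk

Total step count: 7. Longest linear sequence: 7 steps (1 → 18); 5 and 14 enter as purchased compounds.

**Step 2 (key step).**
- Risk: the first electrocyclic opening of 5 is retarded by its vinylogous-ester stabilization, and the [2+2] is slowed because the new bond forms at an alkyne carbon bearing a quaternary substituent. The temperature and time then needed may allow 4 to isomerize by a 1,3-silyl shift, or the ketene to be captured by the phenol already formed.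
- Fallback: it sets out from 4 and comes back at 10, which is desilylated to 11 as in step 2. Ketene generation is moved from the thermal to a photochemical manifold (the diazo-ketone variant of the same benzannulation). Ethyl vinyl ether is lithiated at its α-carbon (t-BuLi, THF) and acylated with N-methoxy-N-methylacetamide to give 3-ethoxybut-3-en-2-one F1. Detrifluoroacetylative diazo transfer (LiN(SiMe3)2, CF3CO2CH2CF3; then MsN3, Et3N) gives 1-diazo-3-ethoxybut-3-en-2-one F2. Irradiation of F2 in the presence of 4 (CH2Cl2, rt) brings about a Wolff rearrangement to the same vinylketene 6 at a temperature where 4 is stable. The [2+2] to 7 follows, and brief warming (toluene, 80 °C) completes the 4π/6π sequence to 10.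

**Step 1.**
- Risk: slow addition of LiCHBr2 to the neopentyl-type ester carbonyl, so that the thermally fragile carbenoid decomposes before it adds.
- Fallback: it sets out from 1 and comes back at 3. Reduction with i-Bu2AlH (CH2Cl2, –78 °C) gives 2,2-dimethylbut-3-enal F3. Ohira–Bestmann homologation (dimethyl (1-diazo-2-oxopropyl)phosphonate, K2CO3, MeOH) gives 3,3-dimethylpent-4-en-1-yne F4. Deprotonation with n-BuLi and oxidation of the acetylide with lithium tert-butyl peroxide (THF, –78 → 0 °C) gives ynolate 3, which is silylated as in step 1.

**Step 3.**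
- Risk: acid-promoted addition of the neighbouring hydroxyl across the vinyl group under the BF3/acetic acid medium, or a second acylation.
- Fallback: it sets out from 11 and comes back at 13, replacing steps 3 and 4 by an anionic sequence without Lewis acid. Double protection (NaH, MOMCl, THF) gives 5-ethoxy-1,3-bis(methoxymethoxy)-2-(2-methylbut-3-en-2-yl)benzene F5. Directed ortho-lithiation between the acetal and ethoxy groups (n-BuLi, THF, 0 °C), followed by N-methoxy-N-methylacetamide, gives 1-[6-ethoxy-2,4-bis(methoxymethoxy)-3-(2-methylbut-3-en-2-yl)phenyl]ethan-1-one F6. Brief dilute HCl in MeOH at rt removes only the acetal ortho to the carbonyl, which is the more labile one, and delivers 13.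

**Step 6.**
- Risk: five-membered closure at the α-carbon (the aurone pathway), which a 6'-alkoxy group is known to favour, or sluggish oxygenation of the electron-rich enone.
- Fallback: it sets out from 15 and comes back at 17, separating ring closure from C3 oxygenation. Oxa-Michael cyclization (NaOAc, EtOH, reflux) gives the flavanone rac-5-ethoxy-7-(methoxymethoxy)-2-(4-methoxyphenyl)-8-(2-methylbut-3-en-2-yl)-2,3-dihydro-4H-chromen-4-one F7. Dehydrogenation (DDQ, 1,4-dioxane, reflux) gives the flavone 5-ethoxy-7-(methoxymethoxy)-2-(4-methoxyphenyl)-8-(2-methylbut-3-en-2-yl)-4H-chromen-4-one F8. C3-lithiation (LiN(i-Pr)2, THF, –78 °C), borylation with B(OMe)3 and oxidation (H2O2, AcOH) install the 3-hydroxyl and give 17.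

**Step 7.**
- Risk: the chelation-assisted cleavage of an ethyl ether is slower than that of a methyl ether. The longer exposure may allow acid-promoted addition of O7 across the vinyl group, or loss of the 4'-methyl ether.
- Fallback: it sets out from 17 and comes back at 18, with O7 masked as an ester during the de-ethylation. Mild methanolic HCl (40 °C) removes the acetal and gives 5-ethoxy-3,7-dihydroxy-2-(4-methoxyphenyl)-8-(2-methylbut-3-en-2-yl)-4H-chromen-4-one F9. Acetylation (Ac2O, pyridine) gives 5-ethoxy-2-(4-methoxyphenyl)-8-(2-methylbut-3-en-2-yl)-4-oxo-4H-chromene-3,7-diyl diacetate F10. BCl3 (CH2Cl2, –78 → 0 °C), now with the C4 carbonyl/O5 pair as the only chelating site and no free O7 nucleophile, gives 5-hydroxy-2-(4-methoxyphenyl)-8-(2-methylbut-3-en-2-yl)-4-oxo-4H-chromene-3,7-diyl diacetate F11. Methanolysis (K2CO3, MeOH, rt) gives 18.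

## Further compounds

F1 | step 2 | 3-ethoxybut-3-en-2-one | C=C(OCC)C(C)=O
F2 | step 2 | 1-diazo-3-ethoxybut-3-en-2-one | C=C(OCC)C(=O)C=[N+]=[N-]
F3 | step 1 | 2,2-dimethylbut-3-enal | C=CC(C)(C)C=O
F4 | step 1 | 3,3-dimethylpent-4-en-1-yne | C=CC(C)(C)C#C
F5 | step 3 | 5-ethoxy-1,3-bis(methoxymethoxy)-2-(2-methylbut-3-en-2-yl)benzene | CCOc1cc(OCOC)c(C(C)(C)C=C)c(OCOC)c1
F6 | step 3 | 1-[6-ethoxy-2,4-bis(methoxymethoxy)-3-(2-methylbut-3-en-2-yl)phenyl]ethan-1-one | CC(=O)c1c(OCC)cc(OCOC)c(C(C)(C)C=C)c1OCOC
F7 | step 6 | rac-5-ethoxy-7-(methoxymethoxy)-2-(4-methoxyphenyl)-8-(2-methylbut-3-en-2-yl)-2,3-dihydro-4H-chromen-4-one (racemic) | COc1ccc(C2CC(=O)c3c(OCC)cc(OCOC)c(C(C)(C)C=C)c3O2)cc1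
F8 | step 6 | 5-ethoxy-7-(methoxymethoxy)-2-(4-methoxyphenyl)-8-(2-methylbut-3-en-2-yl)-4H-chromen-4-one | C=CC(C)(C)c1c(OCOC)cc(OCC)c2c(=O)cc(-c3ccc(OC)cc3)oc12
F9 | step 7 | 5-ethoxy-3,7-dihydroxy-2-(4-methoxyphenyl)-8-(2-methylbut-3-en-2-yl)-4H-chromen-4-one | C=CC(C)(C)c1c(O)cc(OCC)c2c(=O)c(O)c(-c3ccc(OC)cc3)oc12
F10 | step 7 | 5-ethoxy-2-(4-methoxyphenyl)-8-(2-methylbut-3-en-2-yl)-4-oxo-4H-chromene-3,7-diyl diacetate | C=CC(C)(C)c1c(OC(C)=O)cc(OCC)c2c(=O)c(OC(C)=O)c(-c3ccc(OC)cc3)oc12
F11 | step 7 | 5-hydroxy-2-(4-methoxyphenyl)-8-(2-methylbut-3-en-2-yl)-4-oxo-4H-chromene-3,7-diyl diacetate | C=CC(C)(C)c1c(OC(C)=O)cc(O)c2c(=O)c(OC(C)=O)c(-c3ccc(OC)cc3)oc12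
A1 | alternative 1 | 3,5-dihydroxy-2-(4-methoxyphenyl)-7-[(3-methylbut-2-en-1-yl)oxy]-4H-chromen-4-one | COc1ccc(-c2oc3cc(OCC=C(C)C)cc(O)c3c(=O)c2O)cc1
A2 | alternative 2 | 8-iodo-3,5,7-tris(methoxymethoxy)-2-(4-methoxyphenyl)-4H-chromen-4-one | COCOc1cc(OCOC)c2c(=O)c(OCOC)c(-c3ccc(OC)cc3)oc2c1I
A3 | alternative 3 | 5-ethoxy-3-hydroxy-7-(methoxymethoxy)-8-(2-methylbut-3-en-2-yl)-4H-chromen-4-one | C=CC(C)(C)c1c(OCOC)cc(OCC)c2c(=O)c(O)coc12
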